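A plateau is easily taken for a stable product. In the green run X reads 67.0% at 4.00 h and 67.4% at 12.0 h, yet in the ochre run, charged with D in excess, it falls from 85.1% at 4.00 h to 62.6% at 12.0 h. We read this as a loss of X that needs D. That bears on the next flask: we must choose whether to keep its charge and when to stop it.

| setting | green | teal | ochre | flask |
|---|---|---|---|---|
| J | 0.10 M | 0.10 M | 0.050 M | 0.10 M |
| D | 0.075 M | 0.11 M | 0.15 M | 0.150 M |
| remark | run made earlier | run made earlier | run made earlier |  |
| time |  |  |  | 12 h |

| run | time / h | X / % | J / % |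
|---|---|---|---|
| green | 1.00 | 45.0 | 54.8 |
| green | 1.50 | 51.9 | 44.7 |
| green | 2.50 | 59.1 | 38.1 |
| green | 4.00 | 67.0 | 32.2 |
| green | 5.00 | 65.2 | 28.8 |
| green | 8.00 | 67.3 | 25.7 |
| green | 12.0 | 67.4 | 27.7 |
| teal | 1.00 | 60.6 | 38.5 |
| teal | 1.50 | 68.4 | 29.8 |
| teal | 2.50 | 77.3 | 19.4 |
| teal | 4.00 | 81.4 | 12.7 |
| teal | 5.00 | 83.6 | 8.3 |
| teal | 8.00 | 85.5 | 7.2 |
| teal | 12.0 | 87.6 | 4.3 |
| ochre | 1.00 | 76.3 | 22.0 |
| ochre | 2.00 | 86.4 | 4.0 |
| ochre | 4.00 | 85.1 | 0 |
| ochre | 6.00 | 77.4 | 0 |
| ochre | 12.0 | 62.6 | 2.3 |

(each reading ± 1 percentage point)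



Over that ochre stretch D stands near 0.0869 M, counting one D per J turned and one more per X lost. We therefore treat the loss as pseudo-first-order in X, at 0.0384 h⁻¹, and dividing by D gives a loss constant of 0.442 M⁻¹ h⁻¹. The green reading at 1.00 h, put into the integrated second-order law for J + D, gives a making constant of 12.9 M⁻¹ h⁻¹, far larger. Both constants carry the scatter of the readings, 1 percentage point.

The loss constant over the making constant, 3.43%, is our selectivity factor, the turning ratio. On these two steps making and losing both carry D as a factor, so D cancels between them, and we expect X to peak where J over X equals this ratio. We keep the charge of 0.150 M D on 0.10 M J and stop the flask on a reading, when J over X has fallen to that value, not by the clock.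

- when, up to 12 h, the flask holds most X
- the amount of X, in percent of the J charged, at that time

The forecast puts the peak at 3.8 h (3 h to 5 h) with 87.5% of X (85.5% to 89.5%). It takes J at 3.3% of X where we have 3.43%, and adds: “The peak is flat, so the time is uncertain.”

The flask holds most X at 4.13 h, 86.8%, under this scheme:

    J + D → X (k = 0.220 M⁻¹ min⁻¹)
    D + X → E (k = 0.00690 M⁻¹ min⁻¹)
    J + 2 D → L (k = 0.0490 M⁻² min⁻¹)
    J + X → Z (k = 0.00170 M⁻¹ min⁻¹)

At 0.430 h in the flask X goes to E 8.0 times as fast as to Z, and the step to Z makes no difference to the peak time. At 4.13 h J over X in the flask is 3.19%, against the turning ratio of 3.43%. The neighbour charged with 0.090 M of D, 0.900 equiv, ends at 12.0 h with J over X at 17.2%, above the ratio, and holds 78.8% of X there, its best being 78.8%.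

The data stem from a simulated flask with constants of no real substance, noise included.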